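Readings and results are calculated for an exercise, and the scatter is random.

Time is what the east run lacks: its readings stop at 6.00 min and the question runs to 10 min, so a quick number has to stretch them.

common to all: left-handed substrate 1.5 M; right-handed substrate 1.5 M; free catalyst 160 mM

|  | coupling partner | remark | time |
|---|---|---|---|
| east | 0.90 M | run made earlier |  |
| flask | 1.80 M |  | 10 min |

east run (percent of the left-handed substrate and right-handed substrate together charged)

| time / min | right-handed substrate / % | left-handed substrate / % |
|---|---|---|
| 0.833 | 49.9 | 47.9 |
| 1.50 | 49.6 | 46.7 |
| 2.50 | 49.4 | 45.5 |
| 3.00 | 49.7 | 45.1 |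
| 4.00 | 49.7 | 44.2 |
| 5.00 | 49.2 | 43.0 |
| 6.00 | 49.8 | 42.9 |

(scatter of a reading: 0.3 percentage points)

- free catalyst is single-handed; left-handed substrate and right-handed substrate are mirror images of each other, charged as a racemate, each of them at the stated concentration
- the earlier runs were read with a standard deviation of 0.3 percentage points

- whether the excess of right-handed substrate over left-handed substrate among what is left of the two reaches 98% by 10 min (no / yes)
- the highest excess of right-handed substrate over left-handed substrate among what is left of the two up to 10 min

The racemate is the zero of the scale. This is a kinetic resolution, and its measure here is the gap G, the right-handed reading minus the left-handed one, as a fraction of the substrates charged. The right-handed substrate reads near 49.8% in the east run; taking it to stay there, the excess is G/(1−G), and the level asked needs G of 49 points. The east gap reads 2.9 points at 1.50 min and 6.9 points at 6.00 min, which is roughly a square-root bend in time. Taking that bend, and assuming G proportional to the partner charge, gives the gap per molar of coupling partner at 10 min, w, as 0.0990 M⁻¹. In the flask, w gives G of 18 points, less than the level needs, and an excess of 21.7%.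

The forecast says no and 16%, within 9% to 24%, on the grounds that “selectivity is high but activity is the limit”. The reckoning above lands higher, inside that range.

The flask gives no and 19.2%.

    free catalyst + left-handed substrate ⇌ catalyst intermediate A (K = 1.32 M⁻¹, k = 0.465 M⁻¹ s⁻¹)
    free catalyst + right-handed substrate ⇌ catalyst intermediate B (K = 0.270 M⁻¹, k = 0.302 M⁻¹ s⁻¹)
    coupling partner + catalyst intermediate A → free catalyst + left-handed product (k = 0.0399 M⁻¹ s⁻¹)
    coupling partner + catalyst intermediate B → free catalyst + right-handed product (k = 0.00126 M⁻¹ s⁻¹)
    coupling partner ⇌ dormant form (K = 2.45, k = 0.00245 s⁻¹)
    2 free catalyst ⇌ resting dimer, settled at all times (K = 220 M⁻¹)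
    2 free catalyst → spent catalyst (k = 0.0531 M⁻¹ s⁻¹)

At 10.0 min the flask's gap, per molar of partner charged, is 0.0887 M⁻¹, close to w. At the partner charged in the flask, catalyst intermediate A undoes 4.90 times as fast as it couples. Because of that undoing, the flask's excess stands at 19.2%; the run without it reaches 82.2%.

For the neighbour flask with 0.72 M of coupling partner, w gives G of 7.1 points and an excess of 7.64%. The computed top there is 8.33%.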